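If I charge more precatalyst into this flask, the rate at the mark of 10% conversion need not follow the charge; that depends on what the catalyst is doing when the mark is reached.

in all of them: precatalyst 0.05 mol%

| run | left-handed substrate | right-handed substrate | coupling partner | remark |
|---|---|---|---|---|
| midnight | 12 mM | 12 mM | 2 equiv | run made earlier |
| noon | 46 mM | 46 mM | 2 equiv | run made earlier |
| flask | 23 mM | 23 mM | 2.00 equiv |  |

- midnight (time / min: left-handed product / %, left-handed substrate / %): 0.250: 14.4, 35.5; 0.667: 32.3, 17.3; 1.33: 40.4, 8.9; 2.00: 43.2, 6.9; 3.00: 44.1, 5.9; 4.00: 44.4, 5.2; 5.00: 45.2, 5.0
- noon (time / min: left-handed product / %, left-handed substrate / %): 0.667: 47.7, 2.1; 1.33: 48.4, 2.4; 2.00: 48.1, 1.5; 3.00: 47.8, 2.0; 4.00: 48.5, 2.1; 5.00: 48.6, 1.8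

(readings scatter by 0.3 percentage points)

1. factor on the rate of making left-handed product when 10% of the left-handed substrate and right-handed substrate together are converted if precatalyst is charged twice over
2. factor on the rate when 10% of the left-handed substrate and right-handed substrate together are converted if precatalyst is charged at 0.25 mol% instead

- catalyst is single-handed; left-handed substrate and right-handed substrate are mirror images of each other, charged as a racemate, each of them at the stated concentration
- the earlier runs were read with a standard deviation of 0.3 percentage points

First, where does the mark stand? The midnight run already shows 14.4% left-handed product at 0.250 min, more than the mark. This flask has about twice the midnight concentration, and the noon run shows that concentration speeds things up, with 47.7% against 32.3% at 0.667 min. So I put the flask's mark before that first midnight reading.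

Second, is the catalyst complete by then? In the midnight run the average first-order constant of the left-handed substrate goes from 1.37 min⁻¹ to 1.59 min⁻¹ by 0.667 min, rising although coupling partner is being used. I read that as a slow start (induction period), with catalyst still forming well after the mark.

Third, what does that do at the mark? Catalyst then grows with loading times time, so conversion grows with loading times the square of the time. Equal conversion therefore comes at a time that goes as one over the root of the loading, and the catalyst present there goes as the root. That gives 0.500 as my loading exponent, the power of the precatalyst charge that the rate follows at fixed conversion. Doubling gives 1.41, and 0.25 mol% gives 2.24.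

The forecast gives 2 and 5, both above my factors, and its words are "roughly proportional scaling".

The simulation gives 1.47 and 2.40.

    coupling partner + catalyst + left-handed substrate → catalyst + left-handed product (k = 1.50 × 10⁶ M⁻² s⁻¹)
    coupling partner + precatalyst → catalyst + spent reagent (k = 0.930 M⁻¹ s⁻¹)
    coupling partner + catalyst + right-handed substrate → catalyst + right-handed product (k = 7.00 × 10⁵ M⁻² s⁻¹)
    2 coupling partner → homo dimer (k = 0.280 M⁻¹ s⁻¹)

In this flask the lifetime of precatalyst at the charged coupling partner is 0.390 min, and the mark falls earlier than that, at 0.0537 min, which is 0.138 of a lifetime in, and the loading exponent of 0.500 gives 1.41 against the simulated 1.47. In the flask with 0.25 mol% the exponent's 2.24 stands against 2.40, with 94.5% of the catalyst still precatalyst at the same conversion.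

(The earlier runs and the new flask stem from a simulated flask for an exercise; noise was put on by code.)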